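**Retrosynthetic overview**
- The diarylmethane C(sp2)–CH2 bond is disconnected between C2 of ring A and the benzylic carbon of ring B. This gives lanosol 4 (electrophile, via a p-quinone methide) and 3,5-dihydroxy-4-methoxybenzyl alcohol 6 (nucleophile), joined last without protecting groups.
- Lanosol 4 comes from 5-bromovanillin 1 by bromination, O-demethylation and aldehyde reduction.
- Alcohol 6 comes from methyl 3,5-dihydroxy-4-methoxybenzoate 5 by ester reduction.
- No ring is formed; both benzene rings are bought.

Assumption: the target has no stereocentre (it is achiral), so no stereocontrol is needed and the structure is made exactly as the SMILES is written.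
Assumption: metal or boron alkoxide/phenoxide salts of a product that are simply hydrolysed on work-up (steps 2–4) are not counted as separate compounds.

**Step 1**
Reactants: 1 5-bromovanillin (3-bromo-4-hydroxy-5-methoxybenzaldehyde)
Product: 2 2,3-dibromo-4-hydroxy-5-methoxybenzaldehyde (5,6-dibromovanillin)
Conditions: Br2 (1.2 equiv), Fe powder (cat.), NaOAc (1.2 equiv), AcOH, rt
Reagents that add atoms: bromine, BrBr
Why: Fe-assisted electrophilic aromatic bromination goes to the free position para to the OMe group (the other free position is only ortho to OMe), so the second bromine enters next to the first and ortho to CHO, while NaOAc buffers the HBr.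

**Step 2**
Reactants: 2 2,3-dibromo-4-hydroxy-5-methoxybenzaldehyde
Product: 3 2,3-dibromo-4,5-dihydroxybenzaldehyde
Conditions: BBr3 (3 equiv), CH2Cl2, −78 °C to rt; then H2O
Reagents that add atoms: none
Why: BBr3 O-demethylation (Lewis-acid ether cleavage by bromide attack on the O-methyl of the borane adduct) frees the catechol, and the aldehyde and aryl bromides are inert at or below rt.

**Step 3**
Reactants: 3 2,3-dibromo-4,5-dihydroxybenzaldehyde
Product: 4 lanosol, 3,4-dibromo-5-(hydroxymethyl)benzene-1,2-diol
Conditions: NaBH4 (2 equiv), THF/H2O 4:1, 0 °C to rt; then aq. NH4Cl (pH 5–6), EtOAc extraction, no alcohol solvents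
Reagents that add atoms: none
Why: Borohydride reduction of the aldehyde leaves the aryl bromides untouched, and the alcohol-free, near-neutral work-up avoids solvolytic ether formation from the labile p-hydroxybenzyl alcohol.

**Step 4**
Reactants: 5 methyl 3,5-dihydroxy-4-methoxybenzoate
Product: 6 3,5-dihydroxy-4-methoxybenzyl alcohol, 5-(hydroxymethyl)-2-methoxybenzene-1,3-diol
Conditions: LiAlH4 (3.5 equiv), THF, 0 °C to reflux; then aq. Rochelle salt
Reagents that add atoms: none
Why: LiAlH4 ester reduction works here because the two phenoxides formed in situ are meta to the ester and do not deactivate it, and the aryl methyl ether is inert.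

**Step 5**
Reactants: 4 lanosol, 3,4-dibromo-5-(hydroxymethyl)benzene-1,2-diol; 6 3,5-dihydroxy-4-methoxybenzyl alcohol (3 equiv, excess recovered)
Product: 10 3,4-dibromo-5-{[2,4-dihydroxy-6-(hydroxymethyl)-3-methoxyphenyl]methyl}benzene-1,2-diol (target), via lanosol diphenylborinate chelate 7 (not isolated), via boron-chelated p-quinone methide 8 (not isolated), via product diphenylborinate chelate 9 (not isolated)
Conditions: Ph2BOH (10 mol %), MeCN/HFIP 4:1, 40 °C, Ar; then 0.5 M HCl/EtOAc
Reagents that add atoms: none
Why: Proposed new method: catechol-recognising borinic acid catalysis of a dehydrative cross-benzylation — Ph2BOH chelates only the catechol of 4 to give the tetracoordinate borinate 7, a masked catecholate that is also a Lewis-acid-assisted Brønsted acid, so push (borinate oxygen para to CH2OH) and pull (proton relayed by HFIP to the benzylic OH) expel water by 1,6-elimination to give the O→B-activated p-quinone methide 8; C2 of 6 (ortho and para to its two OH groups, C2 and C6 being equivalent by symmetry) adds to the exocyclic CH2 of 8 in a vinylogous Friedel–Crafts 1,6-addition to give 9, and boron exchange onto fresh 4 releases 10, so that one molecule of water is the only by-product of the coupling; 6 and ring A of 10 have no vicinal diol and carry a p-OMe (not p-OH) benzylic alcohol, so they are not ionised, O-alkylated by-products are p-hydroxybenzyl ethers that re-enter through 8, and the excess of 6 suppresses double benzylation; the closest known reaction types are diarylborinic-acid activation of cis-1,2-diols through tetracoordinate borinates and acid-catalysed 1,6-arylation of in situ generated p-quinone methides (Friedel–Crafts benzylation with hydroxybenzyl alcohols); no stereocentre is formed.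

**Compound list**
1 | 5-bromovanillin (3-bromo-4-hydroxy-5-methoxybenzaldehyde) | COc1cc(C=O)cc(Br)c1O | starting material
2 | 2,3-dibromo-4-hydroxy-5-methoxybenzaldehyde | COc1cc(C=O)c(Br)c(Br)c1O | intermediate
3 | 2,3-dibromo-4,5-dihydroxybenzaldehyde | O=Cc1cc(O)c(O)c(Br)c1Br | intermediate
4 | lanosol, 3,4-dibromo-5-(hydroxymethyl)benzene-1,2-diol | OCc1cc(O)c(O)c(Br)c1Br | intermediate
5 | methyl 3,5-dihydroxy-4-methoxybenzoate | COC(=O)c1cc(O)c(OC)c(O)c1 | starting material
6 | 3,5-dihydroxy-4-methoxybenzyl alcohol | COc1c(O)cc(CO)cc1O | intermediate
7 | lanosol diphenylborinate chelate (BPh2 bridging both catechol oxygens of 4, tetracoordinate boron, the oxygen meta to CH2OH still protonated) | OCc1cc2[OH+][B-](c3ccccc3)(c3ccccc3)Oc2c(Br)c1Br | intermediate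
8 | boron-chelated p-quinone methide (2,3-dibromo-4-methylenecyclohexa-2,5-dienone whose carbonyl oxygen is coordinated to the BPh2 held by the neighbouring enol oxygen) | C=C1C=C2O[B-](c3ccccc3)(c3ccccc3)[O+]=C2C(Br)=C1Br | intermediate
9 | product diphenylborinate chelate (BPh2 bridging the catechol oxygens of the target) | COc1c(O)cc(CO)c(Cc2cc3[OH+][B-](c4ccccc4)(c4ccccc4)Oc3c(Br)c2Br)c1O | intermediate
10 | 3,4-dibromo-5-{[2,4-dihydroxy-6-(hydroxymethyl)-3-methoxyphenyl]methyl}benzene-1,2-diol | COc1c(O)cc(CO)c(Cc2cc(O)c(O)c(Br)c2Br)c1O | target

**Totals**
Total step count: 5. Longest linear sequence: 4 steps (1 → 2 → 3 → 4 → 10).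

**Three steps most likely to fail**

Step 5 (the proposed new step). Risks are weak turnover of the borinic acid, competing ionisation of the benzylic alcohol of 6 or 10, and double benzylation. The fallback uses known chemistry and sets out from 4. Instead of 6, the ester 5 (3 equiv) is used as the nucleophile in a conventional Brønsted-acid Friedel–Crafts benzylation (TsOH·H2O 20 mol %, MeCN, 60 °C). Ester 5 has no ionisable benzylic alcohol, so strong acid is tolerated. This gives methyl 2-(2,3-dibromo-4,5-dihydroxybenzyl)-3,5-dihydroxy-4-methoxybenzoate F1. The ester of F1 is then reduced with LiAlH4 (5 equiv, THF, 0 °C, where aryl bromides survive), and the route is rejoined at 10.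

Step 3. Risks are sluggish hydride addition to the phenoxide-deactivated aldehyde, over-reduction through a quinone methide, and loss of the labile product on isolation. The fallback sets out from 3 and masks the catechol first. Ac2O/pyridine gives 3,4-dibromo-5-formyl-1,2-phenylene diacetate F2. The aldehyde is then reduced under non-basic conditions with BH3·THF (0 °C) to 3,4-dibromo-5-(hydroxymethyl)-1,2-phenylene diacetate F3. Cold deacetylation (LiOH, degassed THF/H2O, 0 °C, then pH 4–5) returns to the route at 4.

Step 1. Risks are ipso-bromodeformylation para to the free phenol or a regioisomeric mixture. The fallback sets out from 1 and caps the phenol before bromination. MeI/K2CO3 in DMF gives 3-bromo-4,5-dimethoxybenzaldehyde F4. Bromination (Br2, Fe cat., AcOH) para to the 5-OMe group gives 2,3-dibromo-4,5-dimethoxybenzaldehyde F5. Double O-demethylation with BBr3 (CH2Cl2, −78 °C to rt) rejoins the route at 3, bypassing 2.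

**Further compounds**
F1 | step 5 | methyl 2-(2,3-dibromo-4,5-dihydroxybenzyl)-3,5-dihydroxy-4-methoxybenzoate | COC(=O)c1cc(O)c(OC)c(O)c1Cc1cc(O)c(O)c(Br)c1Br
F2 | step 3 | 3,4-dibromo-5-formyl-1,2-phenylene diacetate | CC(=O)Oc1cc(C=O)c(Br)c(Br)c1OC(C)=O
F3 | step 3 | 3,4-dibromo-5-(hydroxymethyl)-1,2-phenylene diacetate | CC(=O)Oc1cc(CO)c(Br)c(Br)c1OC(C)=O
F4 | step 1 | 3-bromo-4,5-dimethoxybenzaldehyde | COc1cc(C=O)cc(Br)c1OC
F5 | step 1 | 2,3-dibromo-4,5-dimethoxybenzaldehyde | COc1cc(C=O)c(Br)c(Br)c1OC
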